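The numbers in the tables were generated by integration for an exercise, noise included.

A selectivity factor of 3.87 is what I read from the ash run, and I call it N, the charge of starting material times the second-order constant of its quench by protic impurity, divided by the first-order constant of its step to intermediate A.

all flasks: starting material 0.20 M

| charge | protic impurity | remark | time |
|---|---|---|---|
| alder | 0.023 M | run made earlier |  |
| ash | 0.12 M | run made earlier |  |
| dawn | 0.0200 M |  | 80 min |
| noon | 0.0400 M |  | 80 min |
| spring | 0.0800 M |  | 80 min |

| run | time / min | intermediate C / % | target / % | starting material / % | intermediate A / % | intermediate B / % |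
|---|---|---|---|---|---|---|
| alder | 5.00 | 0 | 0 | 89.4 | 7.8 | 0.4 |
| alder | 15.0 | 0.3 | 0 | 71.1 | 19.0 | 2.6 |
| alder | 25.0 | 0.4 | 0 | 58.1 | 25.0 | 7.6 |
| alder | 40.0 | 1.6 | 0 | 43.9 | 30.2 | 15.7 |
| ash | 3.00 | 0.5 | 0 | 85.5 | 4.7 | 0.1 |
| ash | 8.00 | 0 | 0 | 67.4 | 10.7 | 0 |
| ash | 15.0 | 0.5 | 0.6 | 51.0 | 14.9 | 4.1 |
| ash | 40.0 | 1.0 | 0.1 | 23.4 | 19.6 | 12.5 |

(readings scatter by 0.5 percentage points)

- what is said of target includes crystals
- crystals is a solid; its amount is given per volume of the solution
- steps thought possible: intermediate B -> intermediate C; starting material + protic impurity -> quenched substrate; crystals <-> target; intermediate C -> target; starting material -> intermediate A; intermediate A -> intermediate B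

- which of these there is most of at the end, counted by the starting material in it, dawn (starting material / intermediate C / intermediate A / intermediate B)
- which of these there is most of at the end, counted by the starting material in it, noon (starting material / intermediate C / intermediate A / intermediate B)
- which of these there is most of at the end, counted by the starting material in it, spring (starting material / intermediate C / intermediate A / intermediate B)
- the largest of these amounts at the end, in percent of the starting material charged, dawn
- the largest of these amounts at the end, in percent of the starting material charged, noon
- the largest of these amounts at the end, in percent of the starting material charged, spring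

When I divide the two rates, time cancels and the integral closes: the fraction of protic impurity left is exp(−Nm), where m is the share of the charge that has taken the main path. In the ash run at 40.0 min, the missing balance of 43.4%, taken as quenched substrate, and an m of 33.2% give that N; the alder run reads 2.90, so I hold N loosely.

For the end I take the alder starting material at 40.0 min, squared, as what remains at 80 min, and I count the impurity charge as spent to get a first m. The share escaping quench is then 90.6% in dawn and 68.3% in spring. If intermediate B scaled with that share, spring would hold 0.754 of dawn's amount. But N holds no time, so it divides the charge without saying how far along the chain the survivors stand, and one number is not enough.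

The forecast runs that clock and gives 36%, 33.5% and 29% for dawn, noon and spring, a spring-to-dawn ratio of 0.806, with intermediate B on top each time: “B is largest in all three runs, assuming no late change in mechanism.”

    intermediate B → intermediate C (k = 1.10 × 10⁻⁴ s⁻¹)
    starting material + protic impurity → quenched substrate (k = 0.00560 M⁻¹ s⁻¹)
    crystals ⇌ target, rate k3*(cs3 - [target]) while solid is left; crystals form when [target] > cs3 (solubility = 3.80 mM, k = 0.0490 s⁻¹)
    intermediate C → target (k = 3.90 × 10⁻⁴ s⁻¹)
    starting material → intermediate A (k = 2.90 × 10⁻⁴ s⁻¹)
    intermediate A → intermediate B (k = 3.60 × 10⁻⁴ s⁻¹)

Spring ends with intermediate B on top at 26.8%, noon with intermediate B at 31.5% and dawn with intermediate B at 34.1%, a spring-to-dawn ratio of 0.786, above mine and below the forecast's. Spring holds 34.7% quenched substrate and 12.8% starting material at 80.0 min, so m is 52.5%, and exp(−Nm) gives 13.1% of the impurity against 13% left in the flask. A neighbouring flask, the same as spring but charged with 0.80 M of starting material, has N of 15.5 and m of 67.8%, so the rule gives 0.00273%; in that flask protic impurity is the limiting reagent, and 0% of it remains.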